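**Remarks on the chemistry (one line each)**

- Locants: the target numbering is used throughout (C1 allyl bridgehead, C2=C3(OMe), C4 OAc, C5 OMe bridgehead, C6 aryl, C7 methyl, C8 bridging C=O); in the monocyclic compounds the ring atoms carry the locants they acquire in the bicycle, and the side-chain carbonyl is C7, its CH2 is C6.
- Structure check: the target SMILES encodes (1S,4S,5S,6S,7R), with the aryl group exo, the methyl group endo (trans to aryl) and the C4 oxygen syn to the C8 bridge; the monocyclic enedione is (R) at C1 and the bicyclic 3,7,8-trione would be (1R,5R,6S), both consistent with the target.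
- Two points are tightened. The closure is 5-exo-trig only at the acceptor and enol-endo at the nucleophile. The free trione cannot relay the C3/C4 regiochemistry because its most acidic proton is C6–H, so the bicyclic product is carried as its 3-O-silyl enol ether (same skeleton; hydrolysis would give the trione).
- The (S,S)-configured ligand in step 5 is assumed to give the (R) centre; if the sense of induction is the opposite, its enantiomer is used.
- 2,4-Dimethoxyphenol, 3,4-dimethoxybenzyl chloride and allyl methyl carbonate are taken as commercial.

## Structural features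

The target is a bicyclo[3.2.1]oct-2-en-8-one: a six-membered ring C1–C2=C3–C4–C5–C8 and a five-membered ring C1–C7–C6–C5–C8 share the atoms C1, C8 and C5. Five stereocentres are contiguous around the periphery (C4–C5–C6–C7–C1). Two of them are fully substituted bridgeheads flanking the C8 ketone: C1 (all-carbon, allyl) and C5 (methoxy). On the two-carbon bridge the aryl group is exo and the methyl group endo; the C4 acetate points to the side of the C8 bridge. Fragile groups are the C2=C3 methyl enol ether (acid), the C4 acetate β to the C8 ketone (base: acyl migration, retro-aldol), the terminal allyl alkene (hydrogenation, electrophilic oxidants) and the electron-rich veratryl ring. The real difficulty is to build the two quaternary bridgeheads in one absolute sense and to tell apart four oxygenated carbons (C3, C4, C5, C8) and a former C7 carbonyl on a compact skeleton. The key step exploits C5: it is a methoxy-bearing bridgehead between C4 and the C8 carbonyl, i.e. the β-carbon of a 2-methoxy-ene-1,4-dione that has accepted C6 and kept its methoxy group. It keeps it because expulsion would need a C4=C5 double bond at the bridgehead of the six-membered ring.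

## Logic of the disconnections

21 to 19 (through 20): the acetyl C–O bond at C4 is cut and replaced by the silyl ether. The acetate would not survive the enolate chemistry at C3, so it is put on last. No skeletal simplification results, but the most base-labile group is removed. The forward step must unveil the C4 hydroxyl without a free alkoxide (retro-aldol towards C8) and without acid (enol ether).

19 to 18: the O–CH3 bond of the C3 enol ether is cut, leaving a C3 ketone. With a bulky silyloxy group on C4 the only accessible α-hydrogens are on C2, so the enol ether can be made regioselectively and late. The forward step needs kinetic deprotonation at C2 and O- rather than C-methylation.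

18 to 16 (through 17): the C4–O bond is cut. The C3–C4 enol silane of 16 is the regiochemical memory of the ring closure, and its face syn to C8 is the open one. One stereocentre and one oxygen disappear. The oxidant must prefer the enol silane to the allyl alkene, and the silyl group must end on O4.

16 to 15 to 13 (through 14): first the C7–H bond is cut (back to a tertiary oxalate), then the C7–CH3 bond (back to the C7 ketone). A carbonyl at C7 is what makes C6 nucleophilic and what lets C6 be equilibrated to the exo-aryl isomer. The C7 stereocentre is removed. Forward, methyl must add to C7 and not to C8, and hydrogen must be delivered to the exo face of C7.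

13 to 10 (through 12 and 11): the C5–C6 bond is cut. In 10, C5 is the methoxy-bearing β-carbon of a vinylogous ester and C6 is the benzylic α-carbon of the side-chain ketone. One ring and two stereocentres (C5, C6) are removed, and a bicycle becomes a cyclohexenedione with a single stereocentre. The forward step must close at C5 and not at C3, keep the methoxy group, and release the product as the C3 enol silane.

10 to 9: the C3 carbonyl is retraced to its dimethyl ketal. The ketal is what keeps the nucleophile of the next disconnection from being a phenol. The forward hydrolysis must avoid nucleophiles, which would deacylate the β-diketone.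

9 to 7 and 8: the C1–allyl bond is cut. C1 is the central carbon of a cyclic β-diketone, so the bond is made from a prochiral stabilised enolate and a π-allyl palladium complex. The only stereocentre of 10 is removed. The forward step must select one enolate face.

7 to 5 (through 6): 7 is formally the methanol adduct of phenol 5 (C3–OMe and C2–H added). It is made by oxidative dearomatisation and hydride delivery to the doubly activated C1=C2 bond of 6. The ring becomes a simple phenol. Methanol must attack para, and hydride must go only to the alkylidene-dicarbonyl.

5 to 4 to 2 and 3, and 2 to 1: the ketone is retraced to the carbinol, the C6–C7 bond to a benzylic nucleophile and an aldehyde, and the aryl–CHO bond to a phenoxide-directed formylation. The acyl carbon must sit ortho to the phenolic oxygen at a position that is not the most electron-rich one of the ring, so a chelation-directed introduction is used instead of an electrophilic acylation. Two commercial arenes remain. The demand is strict ortho regiocontrol.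

## Other disconnections considered

Alternative 1: The cut is at C5–C6 together with a sacrificial C7–C8 bond, leading back to a four-membered ketone. Forward, an α-methoxy keteniminium ion on a chiral amine (from the amide with Tf2O and a hindered pyridine base) would add to (E)-1,2-dimethoxy-4-(prop-1-enyl)benzene A1 in a [2+2] cycloaddition; hydrolysis should give the trans-3-aryl-2-methoxy-4-methylcyclobutanone A2.
- In its favour: C6 and C7 arrive together, trans by virtue of the alkene geometry, with the methyl group already in place. This is better than the chosen plan, which needs two steps and a radical reduction for C7. There is no enol-endo alignment problem.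
- Against it here: A2 contains only C5–C8. C1, the whole C2–C4 bridge, the allyl group and both quaternary centres are still missing. The C7–C8 bond must be broken again while C1 is inserted (a ring expansion in which migration of C7 rather than C5 is not secured), and C5, still an epimerisable CH, must then be made quaternary. An alkoxy keteniminium ion is a weak electrophile, and with an electron-rich styrene the addition is probably stepwise through a benzylic cation, which could weaken the facial control of the auxiliary.
- Comparison: structurally it solves the easier half (C6/C7) first and postpones the bridgeheads, whereas the chosen plan does the reverse. Mechanistically it is a kinetically controlled cycloaddition, against a conjugate addition whose C6 centre can be corrected. In step economy it should be clearly longer after its key step. The two are equal in relying on one external chiral element for the absolute configuration.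

Alternative 2: The cut is at C1–C7 together with a sacrificial C4–C6 bond. Forward, the masked ortho-quinone 2-allyl-4,6,6-trimethoxy-5-oxocyclohexa-1,3-dienyl O-methylmandelate A3, generated in situ by oxidation of the phenol in methanol, would be trapped by A1 in a [4+2] cycloaddition to give the bicyclo[2.2.2]octenone A4. A later 1,2-shift of C6 from C4 to C5 would turn the [2.2.2] into the [3.2.1] skeleton.
- In its favour: all eight ring carbons, the allyl-bearing C1, the C2=C3 enol ether and the trans C6/C7 pair are assembled in one step. This is better than the chosen plan in skeleton-building economy and equal to it in the reliability of the C6/C7 relationship. Cycloadditions of such dienones with electron-rich alkenes are a well-established reaction type.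
- Against it here: both diene termini are fully substituted, so two quaternary bridgeheads must form against a 1,2-disubstituted dienophile while dimerisation of A3 competes. The orientation must put the aryl carbon on C4. Facial control rests on a remote mandelate. The later shift must move C6 and no other group, and it leaves a tertiary C5 alcohol to be methylated next to a ketone, a C4 ketone to be reduced from its hindered face, and a ketal to be hydrolysed beside an enol ether.
- Comparison: there are fewer steps to the carbon skeleton, but more selectivities are left open (regio, facial, migratory, two late redox adjustments). The chosen plan fixes the absolute configuration by a standard catalytic allylation and forms each ring bond in a defined way.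

Alternative 3: The cut is at C5–C8. Forward, a triazolium-derived carbene would convert the aldehyde of the cycloheptenone carbaldehyde A5 into an acyl-anion equivalent that adds across the seven-membered ring to the C5 ketone, giving the 5-hydroxy-4-silyloxy bicyclic ketone A6.
- In its favour: after the key step only O-methylation at C5 and a silyl-to-acetyl exchange remain. This is better than the chosen plan, which needs five steps after ring closure. C5 follows from C1 through the bridge, which is equal to the chosen plan. The step is organocatalytic and mild.
- Against it here: A5 is a heptasubstituted cycloheptenone with four stereocentres, including a quaternary carbon bearing the aldehyde, and is about as hard to make as the target. The neopentyl aldehyde is hindered towards carbene addition. C6–H between the aryl group and the C5 ketone can epimerise under the basic conditions. The benzoin addition is reversible, and O-methylation of the tertiary α-ketol of A6 invites retro-benzoin or α-ketol shifts.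
- Comparison: it builds the one-carbon bridge last by umpolung, whereas the chosen plan has C8 in the ring from the start and forms the two-carbon bridge by normal-polarity conjugate addition. It is shorter after the key step and much longer before it.

Key step: step 7

Step 1
Reactants: 1 2,4-dimethoxyphenol
Product: 2 2-hydroxy-3,5-dimethoxybenzaldehyde
Conditions: MgCl2, Et3N, (CH2O)n, MeCN, reflux; aq. HCl work-up
Reagents that add atoms: formaldehyde (from paraformaldehyde), C=O
Why: Magnesium-mediated ortho-formylation (Casnati–Skattebøl reaction): the magnesium phenoxide delivers formaldehyde to its own ortho carbon through a chelate and the salicyl alkoxide is oxidised by a second formaldehyde (Oppenauer-type hydride transfer); the only free ortho position is used, so the more electron-rich carbon para to the 2-methoxy group is not attacked, and no Lewis acid strong enough to cleave the guaiacol-type ether is present.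

Step 2
Reactants: 2 2-hydroxy-3,5-dimethoxybenzaldehyde; 3 4-(chloromethyl)-1,2-dimethoxybenzene
Product: 4 rac-2-[2-(3,4-dimethoxyphenyl)-1-hydroxyethyl]-4,6-dimethoxyphenol
Conditions: 3, Mg, THF, 0 °C (ArCH2MgCl, 2.5 equiv); then 2, THF, −20 to 0 °C; aq. NH4Cl
Reagents that add atoms: none
Why: Grignard 1,2-addition to the aldehyde; the first equivalent only deprotonates the phenol and the magnesium phenoxide chelate activates the formyl group; the carbinol centre is racemic and is removed in step 3.

Step 3
Reactants: 4 rac-2-[2-(3,4-dimethoxyphenyl)-1-hydroxyethyl]-4,6-dimethoxyphenol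
Product: 5 2-(3,4-dimethoxyphenyl)-1-(2-hydroxy-3,5-dimethoxyphenyl)ethan-1-one
Conditions: activated MnO2, CH2Cl2, 23 °C
Reagents that add atoms: none
Why: Selective oxidation of an ortho-hydroxybenzylic alcohol by MnO2, which should leave the phenol (hydrogen-bonded to the new ketone) and the methoxyarenes untouched.

Step 4
Reactants: 5 2-(3,4-dimethoxyphenyl)-1-(2-hydroxy-3,5-dimethoxyphenyl)ethan-1-one
Product: 7 rac-6-[(3,4-dimethoxyphenyl)acetyl]-2,4,4-trimethoxycyclohex-2-en-1-one, via quinone monoketal 6 (not isolated)
Conditions: PhI(OAc)2, MeOH, 0 °C; then diethyl 2,6-dimethyl-1,4-dihydropyridine-3,5-dicarboxylate, 0 to 23 °C; aq. NaHCO3 work-up, Et3N-deactivated silica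
Reagents that add atoms: methanol, CO
Why: Oxidative dearomatisation of a para-methoxyphenol by the trivalent iodine reagent, methanol adding para to give the para-quinone monoketal 6; its alkylidene-1,3-dicarbonyl C=C is by far the most electrophilic site and should take up hydride from the dihydropyridine (Hantzsch ester transfer hydrogenation), giving a cyclic 2-acyl ketone that the ketal keeps from re-aromatising as long as acid is excluded.

Step 5
Reactants: 7 rac-6-[(3,4-dimethoxyphenyl)acetyl]-2,4,4-trimethoxycyclohex-2-en-1-one; 8 allyl methyl carbonate
Product: 9 (6R)-6-allyl-6-[(3,4-dimethoxyphenyl)acetyl]-2,4,4-trimethoxycyclohex-2-en-1-one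
Conditions: Pd2(dba)3·CHCl3 (2.5 mol %), (1S,2S)-N,N′-bis[2-(diphenylphosphanyl)benzoyl]cyclohexane-1,2-diamine (6 mol %), toluene, 0 °C
Reagents that add atoms: none
Why: Tsuji–Trost asymmetric allylic alkylation of a prochiral cyclic β-diketone: zerovalent palladium ionises 8, the methoxide released deprotonates 7, and the stabilised enolate attacks the π-allyl complex from outside the metal within the chiral pocket of the ligand, which selects the enolate face and sets C1 as (R); O-allyl isomers can re-ionise, so the C-allylated quaternary product should accumulate.

Step 6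
Reactants: 9 (6R)-6-allyl-6-[(3,4-dimethoxyphenyl)acetyl]-2,4,4-trimethoxycyclohex-2-en-1-one
Product: 10 (6R)-6-allyl-6-[(3,4-dimethoxyphenyl)acetyl]-2-methoxycyclohex-2-ene-1,4-dione
Conditions: oxalic acid (cat.), wet SiO2, CH2Cl2, 23 °C
Reagents that add atoms: water, O
Why: Mild acid hydrolysis of a dimethyl ketal through an oxocarbenium ion that is stabilised by the neighbouring enol ether (the product is a vinylogous ester); the quaternary C1 rules out aromatisation, and no nucleophile is present that could cause retro-Claisen loss of the arylacetyl group.

Step 7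
Reactants: 10 (6R)-6-allyl-6-[(3,4-dimethoxyphenyl)acetyl]-2-methoxycyclohex-2-ene-1,4-dione
Product: 13 (1R,5R,6S)-1-allyl-3-(tert-butyldimethylsilyloxy)-6-(3,4-dimethoxyphenyl)-5-methoxybicyclo[3.2.1]oct-3-ene-7,8-dione (aryl exo), via silyl enol ether 11 (not isolated), via endo-aryl epimer 12 (not isolated)
Conditions: KN(SiMe3)2, THF, −78 °C, then TBSOTf, −78 °C; aq. NaHCO3 work-up, crude; Tf2NH (5 mol %), CH2Cl2, −78 to −30 °C; then DBU (0.3 equiv), 23 °C
Reagents that add atoms: tert-butyldimethylsilyl trifluoromethanesulfonate, CC(C)(C)[Si](C)(C)OS(=O)(=O)C(F)(F)F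
Why: KN(SiMe3)2 removes the most acidic proton (benzylic C6–H next to the C7 ketone) and TBSOTf traps the (Z)-enolate on oxygen as 11. Tf2NH is converted by a little 11 into TBSNTf2, which silylates the vinylogous-ester oxygen on C3 and turns C5 into an alkoxy-stabilised cationic terminus; C6 of the enol silane adds to C5 and the silyl group of the resulting C7 oxocarbenium ion is passed on, so the product is released as the C3–C4 enol silane with the C7 ketone restored, an intramolecular Mukaiyama–Michael addition with silyl transfer whose closest known type is the silyl triflimide- or silyl triflate-catalysed addition of enol silanes to enones and β-alkoxy enones. The ring closed is the five-membered ring C1–C7–C6–C5–C8, 5-exo-trig at the acceptor but enol-endo at the nucleophile, so orbital overlap is imperfect; the strongly electrophilic silylated acceptor and the axial placement of the side chain, which holds C6 over C5, should compensate. The methoxy group stays on C5 because its loss from the C3 enol derivative would need a C4=C5 double bond at the bridgehead (Bredt's rule). The step needs attack at C5 rather than at C3 (also a five-membered closure): conjugate addition is the normal course of enol silanes with activated enones, the C3 terminus carries the bulky silyloxy group, and a 1,2-adduct would be a tertiary silyl aldolate that can revert. C5 is dictated by C1, since the two-atom tether can only reach the ring face that carries the acyl group. C6 is formed under kinetic control (the Z-enol silane approaching from outside the ring should give the endo-aryl epimer 12) and is then equilibrated by DBU through the C7 enol to the exo-aryl isomer 13, in which the aryl group avoids the C2–C4 bridge. Retro-Michael opening during this equilibration is blocked because C3 is locked as the enol silane.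

Step 8
Reactants: 13 (1R,5R,6S)-1-allyl-3-(tert-butyldimethylsilyloxy)-6-(3,4-dimethoxyphenyl)-5-methoxybicyclo[3.2.1]oct-3-ene-7,8-dione
Product: 15 methyl (1R,5R,6R,7R)-1-allyl-3-(tert-butyldimethylsilyloxy)-6-(3,4-dimethoxyphenyl)-5-methoxy-7-methyl-8-oxobicyclo[3.2.1]oct-3-en-7-yl oxalate (7-methyl exo), via tertiary cerium alkoxide 14 (not isolated)
Conditions: MeLi, CeCl3 (anhydrous), THF, −78 °C; then ClC(O)CO2Me, −78 to 0 °C
Reagents that add atoms: methyllithium, [Li]C; methyl chlorooxoacetate, COC(=O)C(=O)Cl
Why: Organocerium 1,2-addition (non-basic, so the acidic C6–H is not removed) to the C7 ketone, then O-acylation of the alkoxide in the same flask; C7 should be preferred to C8 because C8 lies between two fully substituted carbons and is screened by the exo-aryl group on one face and the C2–C4 bridge on the other, and the low temperature with immediate acylation should suppress retro-aldol opening of the β-keto alkoxide; exo attack (methyl exo) is expected, but the C7 configuration is erased in step 9.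

Step 9
Reactants: 15 methyl (1R,5R,6R,7R)-1-allyl-3-(tert-butyldimethylsilyloxy)-6-(3,4-dimethoxyphenyl)-5-methoxy-7-methyl-8-oxobicyclo[3.2.1]oct-3-en-7-yl oxalate
Product: 16 (1R,5S,6S,7R)-1-allyl-3-(tert-butyldimethylsilyloxy)-6-(3,4-dimethoxyphenyl)-5-methoxy-7-methylbicyclo[3.2.1]oct-3-en-8-one (aryl exo, methyl endo)
Conditions: Bu3SnH, AIBN, toluene, 90 °C
Reagents that add atoms: none
Why: Barton–McCombie-type radical deoxygenation of a tertiary methyl oxalate: the stannyl radical adds to the oxalate carbonyl, the C7–O bond fragments to a tertiary radical, and this should take hydrogen from Bu3SnH on the convex exo face (the endo face lies in the pocket under the C2–C4 bridge), which places the methyl group endo and trans to the aryl group, also the thermodynamically preferred arrangement; the allyl group and the enol silane are inert to the chain.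

Step 10
Reactants: 16 (1R,5S,6S,7R)-1-allyl-3-(tert-butyldimethylsilyloxy)-6-(3,4-dimethoxyphenyl)-5-methoxy-7-methylbicyclo[3.2.1]oct-3-en-8-one
Product: 18 (1R,4R,5S,6S,7R)-1-allyl-4-(tert-butyldimethylsilyloxy)-6-(3,4-dimethoxyphenyl)-5-methoxy-7-methylbicyclo[3.2.1]octane-3,8-dione (C4 oxygen syn to C8), via silyloxy epoxide 17 (not isolated)
Conditions: mCPBA, CH2Cl2, −15 to 23 °C; aq. NaHCO3 work-up
Reagents that add atoms: 3-chloroperbenzoic acid, OOC(=O)c1cccc(Cl)c1
Why: Rubottom oxidation: the peracid should epoxidise the electron-rich enol silane far faster than the monosubstituted allyl alkene and on the face syn to C8, the other face being covered by the C6–C7 bridge and its endo-methyl group; opening of 17 and 1,4-silyl migration give the α-silyloxy ketone with the C4 oxygen oriented as in the target.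

Step 11
Reactants: 18 (1R,4R,5S,6S,7R)-1-allyl-4-(tert-butyldimethylsilyloxy)-6-(3,4-dimethoxyphenyl)-5-methoxy-7-methylbicyclo[3.2.1]octane-3,8-dione
Product: 19 (1S,4S,5S,6S,7R)-1-allyl-4-(tert-butyldimethylsilyloxy)-6-(3,4-dimethoxyphenyl)-3,5-dimethoxy-7-methylbicyclo[3.2.1]oct-2-en-8-one
Conditions: KN(SiMe3)2, THF/DMPU, −78 °C; MeOTf, −78 °C; Et3N-buffered work-up
Reagents that add atoms: methyl trifluoromethanesulfonate, COS(=O)(=O)C(F)(F)F
Why: Kinetic deprotonation at the C2 methylene (the C4 methine is shielded by the silyloxy group and the quaternary C5, and C8 has no α-hydrogen) followed by O-alkylation of the potassium enolate with a hard methylating agent in a dipolar medium; C-methylation at C2 is retarded by the adjacent quaternary C1.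

Step 12
Reactants: 19 (1S,4S,5S,6S,7R)-1-allyl-4-(tert-butyldimethylsilyloxy)-6-(3,4-dimethoxyphenyl)-3,5-dimethoxy-7-methylbicyclo[3.2.1]oct-2-en-8-one
Product: 21 (1S,4S,5S,6S,7R)-1-allyl-6-(3,4-dimethoxyphenyl)-3,5-dimethoxy-7-methyl-8-oxobicyclo[3.2.1]oct-2-en-4-yl acetate, via allylic alcohol 20 (not isolated)
Conditions: Bu4NF, AcOH, THF, 0 °C; then Et3N, Ac2O, DMAP, 23 °C
Reagents that add atoms: acetic anhydride, CC(=O)OC(C)=O
Why: Fluoride cleavage of the silyl ether, buffered with acetic acid so that no free C4 alkoxide builds up (retro-aldol towards C8) and the enol ether is not hydrolysed, then DMAP-catalysed acetylation of the hindered allylic alcohol 20; no stereocentre is touched.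

**Compound list**

1 | 2,4-dimethoxyphenol | COc1ccc(O)c(OC)c1 | starting material
2 | 2-hydroxy-3,5-dimethoxybenzaldehyde | COc1cc(OC)c(O)c(C=O)c1 | intermediate
3 | 4-(chloromethyl)-1,2-dimethoxybenzene | COc1ccc(CCl)cc1OC | starting material
4 | rac-2-[2-(3,4-dimethoxyphenyl)-1-hydroxyethyl]-4,6-dimethoxyphenol | COc1cc(OC)c(O)c(C(O)Cc2ccc(OC)c(OC)c2)c1 | intermediate
5 | 2-(3,4-dimethoxyphenyl)-1-(2-hydroxy-3,5-dimethoxyphenyl)ethan-1-one | COc1cc(OC)c(O)c(C(=O)Cc2ccc(OC)c(OC)c2)c1 | intermediate
6 | 2-[(3,4-dimethoxyphenyl)acetyl]-4,4,6-trimethoxycyclohexa-2,5-dien-1-one | COC1=CC(OC)(OC)C=C(C(=O)Cc2ccc(OC)c(OC)c2)C1=O | intermediate (not isolated)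
7 | rac-6-[(3,4-dimethoxyphenyl)acetyl]-2,4,4-trimethoxycyclohex-2-en-1-one (keto–enol mixture, drawn as diketone) | COC1=CC(OC)(OC)CC(C(=O)Cc2ccc(OC)c(OC)c2)C1=O | intermediate
8 | allyl methyl carbonate | C=CCOC(=O)OC | starting material
9 | (6R)-6-allyl-6-[(3,4-dimethoxyphenyl)acetyl]-2,4,4-trimethoxycyclohex-2-en-1-one | C=CC[C@]1(C(=O)Cc2ccc(OC)c(OC)c2)CC(OC)(OC)C=C(OC)C1=O | intermediate
10 | (6R)-6-allyl-6-[(3,4-dimethoxyphenyl)acetyl]-2-methoxycyclohex-2-ene-1,4-dione | C=CC[C@]1(C(=O)Cc2ccc(OC)c(OC)c2)CC(=O)C=C(OC)C1=O | intermediate (precursor of the key step)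
11 | (6R)-6-allyl-6-[(Z)-1-(tert-butyldimethylsilyloxy)-2-(3,4-dimethoxyphenyl)ethenyl]-2-methoxycyclohex-2-ene-1,4-dione | C=CC[C@]1(/C(O[Si](C)(C)C(C)(C)C)=C/c2ccc(OC)c(OC)c2)CC(=O)C=C(OC)C1=O | intermediate (not isolated)
12 | (1R,5R,6R)-1-allyl-3-(tert-butyldimethylsilyloxy)-6-(3,4-dimethoxyphenyl)-5-methoxybicyclo[3.2.1]oct-3-ene-7,8-dione (aryl endo) | C=CC[C@]12CC(O[Si](C)(C)C(C)(C)C)=C[C@](OC)(C1=O)[C@@H](c1ccc(OC)c(OC)c1)C2=O | intermediate (not isolated)
13 | (1R,5R,6S)-1-allyl-3-(tert-butyldimethylsilyloxy)-6-(3,4-dimethoxyphenyl)-5-methoxybicyclo[3.2.1]oct-3-ene-7,8-dione (aryl exo) | C=CC[C@]12CC(O[Si](C)(C)C(C)(C)C)=C[C@](OC)(C1=O)[C@H](c1ccc(OC)c(OC)c1)C2=O | intermediate (product of the key step)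
14 | (1R,5R,6R,7R)-1-allyl-3-(tert-butyldimethylsilyloxy)-6-(3,4-dimethoxyphenyl)-7-hydroxy-5-methoxy-7-methylbicyclo[3.2.1]oct-3-en-8-one (methyl exo, hydroxyl endo; formed as its cerium alkoxide) | C=CC[C@]12CC(O[Si](C)(C)C(C)(C)C)=C[C@](OC)(C1=O)[C@H](c1ccc(OC)c(OC)c1)[C@@]2(C)O | intermediate (not isolated)
15 | methyl (1R,5R,6R,7R)-1-allyl-3-(tert-butyldimethylsilyloxy)-6-(3,4-dimethoxyphenyl)-5-methoxy-7-methyl-8-oxobicyclo[3.2.1]oct-3-en-7-yl oxalate | C=CC[C@]12CC(O[Si](C)(C)C(C)(C)C)=C[C@](OC)(C1=O)[C@H](c1ccc(OC)c(OC)c1)[C@@]2(C)OC(=O)C(=O)OC | intermediate
16 | (1R,5S,6S,7R)-1-allyl-3-(tert-butyldimethylsilyloxy)-6-(3,4-dimethoxyphenyl)-5-methoxy-7-methylbicyclo[3.2.1]oct-3-en-8-one (aryl exo, methyl endo) | C=CC[C@]12CC(O[Si](C)(C)C(C)(C)C)=C[C@](OC)(C1=O)[C@H](c1ccc(OC)c(OC)c1)[C@H]2C | intermediate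
17 | 3,4-epoxide of 16, oxirane oxygen on the face syn to C8, silyloxy group on C3 | C=CC[C@]12C[C@]3(O[Si](C)(C)C(C)(C)C)O[C@@H]3[C@](OC)(C1=O)[C@H](c1ccc(OC)c(OC)c1)[C@H]2C | intermediate (not isolated)
18 | (1R,4R,5S,6S,7R)-1-allyl-4-(tert-butyldimethylsilyloxy)-6-(3,4-dimethoxyphenyl)-5-methoxy-7-methylbicyclo[3.2.1]octane-3,8-dione | C=CC[C@]12CC(=O)[C@H](O[Si](C)(C)C(C)(C)C)[C@](OC)(C1=O)[C@H](c1ccc(OC)c(OC)c1)[C@H]2C | intermediate
19 | (1S,4S,5S,6S,7R)-1-allyl-4-(tert-butyldimethylsilyloxy)-6-(3,4-dimethoxyphenyl)-3,5-dimethoxy-7-methylbicyclo[3.2.1]oct-2-en-8-one | C=CC[C@]12C=C(OC)[C@H](O[Si](C)(C)C(C)(C)C)[C@](OC)(C1=O)[C@H](c1ccc(OC)c(OC)c1)[C@H]2C | intermediate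
20 | (1S,4S,5S,6S,7R)-1-allyl-6-(3,4-dimethoxyphenyl)-4-hydroxy-3,5-dimethoxy-7-methylbicyclo[3.2.1]oct-2-en-8-one | C=CC[C@]12C=C(OC)[C@H](O)[C@](OC)(C1=O)[C@H](c1ccc(OC)c(OC)c1)[C@H]2C | intermediate (not isolated)
21 | (1S,4S,5S,6S,7R)-1-allyl-6-(3,4-dimethoxyphenyl)-3,5-dimethoxy-7-methyl-8-oxobicyclo[3.2.1]oct-2-en-4-yl acetate | C=CC[C@]12C=C(OC)[C@H](OC(C)=O)[C@](OC)(C1=O)[C@H](c1ccc(OC)c(OC)c1)[C@H]2C | target

**Step count and least certain steps**

Total: 12 steps. Longest linear sequence: 12 steps (from 1; 3 and 8 are purchased).

Step 7 (key step). The closure may be slow because the enol-endo nucleophile cannot align its π orbital well with C5. The silyl enol ether could then be lost by protodesilylation, or add 1,2 at C3. The fallback changes the mode of activation from an electrophile-activated, kinetically controlled Mukaiyama process to a reversible anionic addition. It sets out from 10: KN(SiMe3)2 (1.05 equiv) in THF is warmed from −78 to −30 °C, so that the potassium enolate can add reversibly to the C3 carbonyl and irreversibly to C5. The C3 enolate of the adduct is then trapped at −78 °C with TBSOTf before proton transfer from C6–H can relocate it, and DBU equilibrates C6. The route is rejoined at 13; no compound outside the list is made (F0).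

Step 5. Facial discrimination of the enolate by the ligand may be incomplete for this particular β-diketone, giving material of insufficient enantiomeric purity. The fallback replaces asymmetric catalysis by resolution. It sets out from 7: allylation with 8 and Pd(PPh3)4 in THF should give the racemic 6-allyl-6-[(3,4-dimethoxyphenyl)acetyl]-2,4,4-trimethoxycyclohex-2-en-1-one F1. This is separated by preparative chromatography on a chiral stationary phase; the (6S)-enantiomer F2 is discarded and the (6R)-enantiomer is 9, where the route is rejoined.

Step 8. Methyl transfer may go to the strained, α-methoxy-substituted C8 ketone (chelation), or the β-keto alkoxide may open by retro-aldol cleavage. The fallback takes C8 out of play. It sets out from 13: KN(SiMe3)2 masks C7 as its enolate, and i-Bu2AlH at −78 °C then reduces the only remaining ketone, giving after work-up and brief DBU equilibration of C6 the 1-allyl-3-(tert-butyldimethylsilyloxy)-6-(3,4-dimethoxyphenyl)-8-hydroxy-5-methoxybicyclo[3.2.1]oct-3-en-7-one F3. MeLi/CeCl3 (excess, −78 °C) adds to the single ketone to give the 7-methyl-7,8-diol F4. Dess–Martin periodinane (NaHCO3-buffered) oxidises only the secondary C8 carbinol and returns the tertiary alcohol 14, now isolated. Acylation with ClC(O)CO2Me, DMAP and Et3N rejoins the route at 15.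

Step 9. Hydrogen transfer may occur partly on the endo face, anti to the neighbouring aryl group, giving the 7-epimer; the tertiary oxalate may also eliminate. The fallback avoids the oxalate and uses a hydrogen-atom-transfer hydrogenation that is biased towards the more stable diastereomer and prefers 1,1-disubstituted over monosubstituted alkenes. It sets out from 13: Petasis methylenation (Cp2TiMe2, toluene, 65 °C) at the less shielded C7 ketone should give the 7-methylidene compound 1-allyl-3-(tert-butyldimethylsilyloxy)-6-(3,4-dimethoxyphenyl)-5-methoxy-7-methylidenebicyclo[3.2.1]oct-3-en-8-one F5. Mn(dpm)3, PhSiH3 and t-BuOOH in i-PrOH then reduce the exocyclic alkene, and the route is rejoined at 16.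

Step 11. The enolate may be methylated on carbon at C2, or deprotonation may stray to C4 with silyl migration or epimerisation. The fallback makes the enol ether by elimination from a ketal instead of by enolate alkylation. It sets out from 18: MeOSiMe3 with catalytic TMSOTf at −78 °C should give the 3,3-dimethyl ketal 1-allyl-4-(tert-butyldimethylsilyloxy)-6-(3,4-dimethoxyphenyl)-3,3,5-trimethoxy-7-methylbicyclo[3.2.1]octan-8-one F6. TMSOTf and i-Pr2NEt then eliminate methanol towards the unhindered C2 methylene, and the route is rejoined at 19.

## Further compounds

F0 | step 7 | none | none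
F1 | step 5 | rac-6-allyl-6-[(3,4-dimethoxyphenyl)acetyl]-2,4,4-trimethoxycyclohex-2-en-1-one | C=CCC1(C(=O)Cc2ccc(OC)c(OC)c2)CC(OC)(OC)C=C(OC)C1=O
F2 | step 5 | (6S)-6-allyl-6-[(3,4-dimethoxyphenyl)acetyl]-2,4,4-trimethoxycyclohex-2-en-1-one | C=CC[C@@]1(C(=O)Cc2ccc(OC)c(OC)c2)CC(OC)(OC)C=C(OC)C1=O
F3 | step 8 | 1-allyl-3-(tert-butyldimethylsilyloxy)-6-(3,4-dimethoxyphenyl)-8-hydroxy-5-methoxybicyclo[3.2.1]oct-3-en-7-one (aryl exo; hydroxyl drawn on the side of the C2–C4 bridge, its configuration being of no consequence) | C=CC[C@]12CC(O[Si](C)(C)C(C)(C)C)=C[C@](OC)([C@@H]1O)[C@H](c1ccc(OC)c(OC)c1)C2=O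
F4 | step 8 | 1-allyl-3-(tert-butyldimethylsilyloxy)-6-(3,4-dimethoxyphenyl)-5-methoxy-7-methylbicyclo[3.2.1]oct-3-ene-7,8-diol (7-methyl exo) | C=CC[C@]12CC(O[Si](C)(C)C(C)(C)C)=C[C@](OC)([C@@H]1O)[C@H](c1ccc(OC)c(OC)c1)[C@@]2(C)O
F5 | step 9 | 1-allyl-3-(tert-butyldimethylsilyloxy)-6-(3,4-dimethoxyphenyl)-5-methoxy-7-methylidenebicyclo[3.2.1]oct-3-en-8-one (aryl exo) | C=CC[C@]12CC(O[Si](C)(C)C(C)(C)C)=C[C@](OC)(C1=O)[C@H](c1ccc(OC)c(OC)c1)C2=C
F6 | step 11 | 1-allyl-4-(tert-butyldimethylsilyloxy)-6-(3,4-dimethoxyphenyl)-3,3,5-trimethoxy-7-methylbicyclo[3.2.1]octan-8-one (stereocentres as in 18) | C=CC[C@]12CC(OC)(OC)[C@H](O[Si](C)(C)C(C)(C)C)[C@](OC)(C1=O)[C@H](c1ccc(OC)c(OC)c1)[C@H]2C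
A1 | alternative 1 | (E)-1,2-dimethoxy-4-(prop-1-enyl)benzene | C/C=C/c1ccc(OC)c(OC)c1
A2 | alternative 1 | 3-(3,4-dimethoxyphenyl)-2-methoxy-4-methylcyclobutanone (aryl and methyl trans) | O=C1[C@@H](OC)[C@H](c2ccc(OC)c(OC)c2)[C@H]1C
A3 | alternative 2 | 2-allyl-4,6,6-trimethoxy-5-oxocyclohexa-1,3-dienyl O-methylmandelate (masked ortho-quinone) | C=CCC1=CC(OC)=C(OC(=O)[C@@H](OC)c2ccccc2)C(=O)C1(OC)OC
A4 | alternative 2 | bicyclo[2.2.2]oct-5-en-2-one adduct (C4–C6 bonded, C5 ketone, C8 dimethyl ketal) | C=CC[C@]12C=C(OC)[C@](OC(=O)[C@@H](OC)c3ccccc3)(C(=O)C1(OC)OC)[C@H](c1ccc(OC)c(OC)c1)[C@H]2C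
A5 | alternative 3 | 1-allyl-4-(tert-butyldimethylsilyloxy)-6-(3,4-dimethoxyphenyl)-3-methoxy-7-methyl-5-oxocyclohept-2-ene-1-carbaldehyde | C=CC[C@@]1(C=O)C=C(OC)[C@H](O[Si](C)(C)C(C)(C)C)C(=O)[C@H](c2ccc(OC)c(OC)c2)[C@H]1C
A6 | alternative 3 | 5-hydroxy-4-(tert-butyldimethylsilyloxy)bicyclo[3.2.1]oct-2-en-8-one benzoin product | C=CC[C@]12C=C(OC)[C@H](O[Si](C)(C)C(C)(C)C)[C@](O)(C1=O)[C@H](c1ccc(OC)c(OC)c1)[C@H]2C
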